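The cyclopentane is opened between the methyl-bearing ring carbon (C2) and the benzoyloxy-bearing ring carbon (C3). A trans-2-methylcyclopentanol is the signature of a 5-exo ketyl–olefin closure: SmI2 reduces a C3 aldehyde to its ketyl, which adds to the inner carbon of an allyl group on the quaternary acetoxy carbon (C15); the alkene terminus becomes the C2 methyl. One operation thus closes the ring and sets C2 and C3 under control of C4 and C15. The precursor is an acyclic α-alkenyl aldehyde that already carries C4, C15 and the C13/C14 pair, built from furan-2(5H)-one by asymmetric conjugate addition, allylation, hydroxylation and crotylboration.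

Key step: step 9

Remark on locants: ring carbons are C15 (acetoxy carbon), C1 (CH2), C2 (CH–CH3), C3 (CH–OBz) and C4 (CH carrying the enal arm C5=C6–C7); the long arm is C14 (CH–OAc), C13 (CH–CH3), C12=C11, C10 (CMe2), C9 (C=O), C8. TBS = tert-butyldimethylsilyl, pin = pinacolato.

Assumption: the absolute sense of the two catalyst-controlled steps (2 and 6) is taken from the accepted models for these catalyst classes; the mirror-image ligand or acid would be used if the opposite sense were found.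

Step 1
Reactants: 1 tert-butyldimethyl(prop-2-yn-1-yloxy)silane
Product: 2 tert-butyldimethyl{[(2E)-2-methyl-3-(4,4,5,5-tetramethyl-1,3,2-dioxaborolan-2-yl)prop-2-en-1-yl]oxy}silane
Conditions: CuCl (10 mol %), Xantphos (10 mol %), NaOt-Bu (1.5 equiv), B2pin2 (1.2 equiv), MeI (3 equiv), THF, rt
Reagents that add atoms: bis(pinacolato)diboron, CC1(C)OB(OC1(C)C)B1OC(C)(C)C(C)(C)O1; iodomethane, CI
Why: copper-catalysed carboboration of a terminal alkyne, in which syn borylcupration puts boron on the terminal carbon and the alkenylcopper is methylated with retention, should give the E alkenylboronate with methyl cis to boron (no stereocentre is formed).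

Step 2
Reactants: 2 alkenylboronate; 3 furan-2(5H)-one
Product: 4 (4S)-4-[(1E)-3-(TBS-oxy)-2-methylprop-1-en-1-yl]oxolan-2-one
Conditions: [Rh(OH)((S)-binap)]2 (3 mol %), 2 (1.5 equiv), dioxane/H2O 10:1, 50 °C
Reagents that add atoms: none
Why: Hayashi–Miyaura rhodium-catalysed asymmetric 1,4-addition (boron-to-rhodium alkenyl transfer, insertion of the butenolide, hydrolysis of the oxa-π-allyl), in which (S)-BINAP is expected by the accepted enone-face model to deliver the alkenyl group to the face that makes C4 S.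

Step 3
Reactants: 4 lactone; 5 allyl bromide
Product: 7 (3R,4R)-3-(prop-2-en-1-yl)-4-[(1E)-3-(TBS-oxy)-2-methylprop-1-en-1-yl]oxolan-2-one, via lithium enolate 6 (not isolated)
Conditions: LiN(i-Pr)2 (1.1 equiv), THF, −78 °C; then 5, −78 → −30 °C
Reagents that add atoms: none
Why: lactone enolate alkylation, in which the allyl group should enter anti to the C4 alkenyl group to give the trans lactone (this centre is erased in the next step).

Step 4
Reactants: 7 trans-allyl lactone
Product: 9 (3R,4S)-3-hydroxy-3-(prop-2-en-1-yl)-4-[(1E)-3-(TBS-oxy)-2-methylprop-1-en-1-yl]oxolan-2-one, via potassium enolate 8 (not isolated)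
Conditions: KN(SiMe3)2 (1.2 equiv), THF, −78 °C; then 2-(phenylsulfonyl)-3-phenyloxaziridine (1.5 equiv); AcOH quench
Reagents that add atoms: 2-(phenylsulfonyl)-3-phenyloxaziridine (Davis oxaziridine), O=S(=O)(c1ccccc1)N1OC1c1ccccc1
Why: Davis enolate hydroxylation, in which the oxidant should approach the planar enolate anti to the C4 alkenyl group, placing hydroxyl trans and allyl cis to it and so setting the quaternary C15 as R.

Step 5
Reactants: 9 hydroxy lactone
Product: 10 (3R,4S)-3-(prop-2-en-1-yl)-4-[(1E)-3-(TBS-oxy)-2-methylprop-1-en-1-yl]oxolane-2,3-diol (lactol, both anomers)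
Conditions: i-Bu2AlH (2.3 equiv), CH2Cl2, −78 °C; aq. KNaC4H4O6
Reagents that add atoms: none
Why: half-reduction of a γ-lactone by i-Bu2AlH through the stable aluminium acetal (the first equivalent is consumed by the tertiary hydroxyl), with the anomeric centre formed as a mixture that is lost in the next step.

Step 6
Reactants: 10 lactol; 11 (E)-crotylboronic acid pinacol ester
Product: 12 (2S,3R,4R,5R)-2-[(1E)-3-(TBS-oxy)-2-methylprop-1-en-1-yl]-5-methyl-3-(prop-2-en-1-yl)hept-6-ene-1,3,4-triol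
Conditions: 11 (2.5 equiv), (R)-3,3'-bis(2,4,6-triisopropylphenyl)-1,1'-binaphthyl-2,2'-diyl hydrogen phosphate ((R)-TRIP, 10 mol %), 4 Å MS, toluene, 0 °C → rt; aq. NaHCO3
Reagents that add atoms: none
Why: Brønsted acid-catalysed crotylboration of the ring-opened hydroxy aldehyde, in which the closed chair transition state turns the E geometry into the 13,14-anti relationship and the (R)-acid is expected to direct attack to the re face of the aldehyde (C14 R, hence C13 R), the face also favoured by a chelate-like alignment of the free C15 hydroxyl with the carbonyl.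

Step 7
Reactants: 12 triol
Product: 13 (2S,3E)-2-{(4R,5R)-5-[(2R)-but-3-en-2-yl]-2,2-dimethyl-4-(prop-2-en-1-yl)-1,3-dioxolan-4-yl}-5-(TBS-oxy)-4-methylpent-3-en-1-ol
Conditions: 2,2-dimethoxypropane (5 equiv), PPTS (10 mol %), acetone, rt
Reagents that add atoms: 2,2-dimethoxypropane, COC(C)(C)OC
Why: acid-catalysed transketalisation under equilibrating conditions, which should favour the five-membered dioxolane across the C14/C15 diol over the six-membered dioxane to the primary hydroxyl and so leave C3–OH free (no stereocentre changes).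

Step 8
Reactants: 13 acetonide alcohol
Product: 14 (2R,3E)-2-{(4R,5R)-5-[(2R)-but-3-en-2-yl]-2,2-dimethyl-4-(prop-2-en-1-yl)-1,3-dioxolan-4-yl}-5-(TBS-oxy)-4-methylpent-3-enal
Conditions: Dess–Martin periodinane (1.3 equiv), pyridine (5 equiv), CH2Cl2, 0 °C; used at once
Reagents that add atoms: none
Why: Dess–Martin oxidation under buffered, non-basic conditions, which should give the aldehyde without epimerisation at C4 or migration of the β,γ-double bond into conjugation (the descriptor at C4 changes only because CHO outranks C15).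

Step 9
Reactants: 14 aldehyde
Product: 15 (4R,5R,6S,7S,8R)-4-[(2R)-but-3-en-2-yl]-6-[(1E)-3-(TBS-oxy)-2-methylprop-1-en-1-yl]-2,2,8-trimethyl-1,3-dioxaspiro[4.4]nonan-7-ol
Conditions: SmI2 (3 equiv), HMPA (10 equiv), t-BuOH (2 equiv), THF, −78 → 0 °C; 14 added slowly
Reagents that add atoms: none
Why: SmI2 activated by HMPA transfers one electron to the aldehyde to give the C3 ketyl radical, which adds 5-exo-trig to the inner carbon (C2) of the allyl group on C15, and the primary radical left on the terminal carbon is reduced by a second SmI2 and protonated by t-BuOH, so that this carbon ends as the C2 methyl. This is the known SmI2-mediated ketyl–olefin reductive cyclisation of δ,ε-unsaturated carbonyl compounds. The ring closes through a chair-like (Beckwith–Houk) transition state with the C4 alkenyl group and the C14 arm on C15 pseudo-equatorial, which puts the new methyl trans to the C4 substituent and cis to C14 and so should fix C2 as R. The bulky O–Sm(HMPA)n group of the ketyl turns away from the alkene (the anti preference of samarium ketyls), which should give the trans C2-methyl/C3-hydroxyl pair (C3 S) and leaves the C3 oxygen cis to the dioxolane oxygen on C15, an arrangement that trivalent samarium can bridge. The step needs 5-exo closure onto the allyl group to outrun 6-exo attack on the butenyl vinyl group, pinacol coupling and simple reduction; the general kinetic preference for 5-exo closure, the quaternary C15 and slow addition of 14 to excess SmI2 should secure this, while the acetonide keeps the C15 oxygen from β-elimination and the C14 oxygen from lactol formation.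

Step 10
Reactants: 15 cyclopentanol
Product: 16 (4R,5R,6S,7S,8R)-4-[(2R)-but-3-en-2-yl]-6-[(1E)-3-(TBS-oxy)-2-methylprop-1-en-1-yl]-2,2,8-trimethyl-1,3-dioxaspiro[4.4]nonan-7-yl benzoate
Conditions: BzCl (1.5 equiv), pyridine, DMAP (cat.), CH2Cl2, 0 °C → rt
Reagents that add atoms: benzoyl chloride, O=C(Cl)c1ccccc1
Why: DMAP-catalysed acylation of the only free hydroxyl (C3–OH), with retention at C3.

Step 11
Reactants: 16 benzoate
Product: 17 (1S,2S,3R,5R)-3-hydroxy-3-[(1R,2R)-1-hydroxy-2-methylbut-3-en-1-yl]-2-[(1E)-3-hydroxy-2-methylprop-1-en-1-yl]-5-methylcyclopentyl benzoate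
Conditions: p-TsOH·H2O (0.2 equiv), MeOH, rt
Reagents that add atoms: none
Why: acid-catalysed transacetalisation of the acetonide and methanolysis of the primary silyl ether, with the benzoate stable and its migration to the tertiary C15 hydroxyl thermodynamically disfavoured.

Step 12
Reactants: 17 triol
Product: 18 (1S,2S,3R,5R)-3-hydroxy-3-[(1R,2R)-1-hydroxy-2-methylbut-3-en-1-yl]-5-methyl-2-[(1E)-2-methyl-3-oxoprop-1-en-1-yl]cyclopentyl benzoate
Conditions: activated MnO2 (20 equiv), CH2Cl2, rt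
Reagents that add atoms: none
Why: MnO2 oxidation is selective for the allylic primary alcohol and should leave the secondary/tertiary diol and the E geometry untouched.

Step 13
Reactants: 18 enal diol
Product: 19 (1S,2S,3R,5R)-3-acetoxy-3-[(1R,2R)-1-acetoxy-2-methylbut-3-en-1-yl]-5-methyl-2-[(1E)-2-methyl-3-oxoprop-1-en-1-yl]cyclopentyl benzoate
Conditions: Ac2O (6 equiv), Et3N (8 equiv), DMAP (0.5 equiv), CH2Cl2, rt → 40 °C
Reagents that add atoms: acetic anhydride, CC(=O)OC(C)=O
Why: Steglich-type DMAP-catalysed acetylation, forcing enough to acylate the tertiary C15 hydroxyl after C14–OH, with no stereocentre touched.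

Step 14
Reactants: 20 2,2-dimethylbut-3-enoic acid
Product: 22 3,3-dimethylpent-4-en-2-one, via dilithium gem-diolate 21 (not isolated)
Conditions: MeLi (2.2 equiv), Et2O, 0 °C → rt; poured into cold aq. HCl
Reagents that add atoms: methyllithium, [Li]C
Why: methyl ketone synthesis from a carboxylic acid, in which the lithium carboxylate adds one MeLi and the resulting dianion does not collapse to the ketone until hydrolysis.

Step 15
Reactants: 19 diacetate enal; 22 3,3-dimethylpent-4-en-2-one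
Product: 23 (1S,2S,3R,5R)-3-acetoxy-3-[(1R,2R,3E)-1-acetoxy-2,5,5-trimethyl-6-oxohept-3-en-1-yl]-5-methyl-2-[(1E)-2-methyl-3-oxoprop-1-en-1-yl]cyclopentyl benzoate (CNP0489076.2)
Conditions: second-generation Hoveyda–Grubbs catalyst (10 mol %), 22 (8 equiv), CH2Cl2, 40 °C, argon sparge
Reagents that add atoms: none
Why: olefin cross-metathesis between the vinyl group of 19 and that of 22, whose quaternary allylic carbon suppresses self-metathesis and should enforce the E alkene, while the electron-poor trisubstituted enal is inert to the ruthenium alkylidene.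

Compound list

1 | tert-butyldimethyl(prop-2-yn-1-yloxy)silane | C#CCO[Si](C)(C)C(C)(C)C | starting material
2 | tert-butyldimethyl{[(2E)-2-methyl-3-(4,4,5,5-tetramethyl-1,3,2-dioxaborolan-2-yl)prop-2-en-1-yl]oxy}silane | C/C(CO[Si](C)(C)C(C)(C)C)=C\B1OC(C)(C)C(C)(C)O1 | intermediate
3 | furan-2(5H)-one | O=C1C=CCO1 | starting material
4 | (4S)-4-[(1E)-3-(TBS-oxy)-2-methylprop-1-en-1-yl]oxolan-2-one | O=C1OC[C@@H](C1)/C=C(\C)CO[Si](C)(C)C(C)(C)C | intermediate
5 | allyl bromide (3-bromoprop-1-ene) | C=CCBr | starting material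
6 | lithium enolate of 4 (not isolated) | [Li]OC1=C[C@H](CO1)/C=C(\C)CO[Si](C)(C)C(C)(C)C | intermediate
7 | (3R,4R)-3-(prop-2-en-1-yl)-4-[(1E)-3-(TBS-oxy)-2-methylprop-1-en-1-yl]oxolan-2-one | O=C1OC[C@@H]([C@H]1CC=C)/C=C(\C)CO[Si](C)(C)C(C)(C)C | intermediate
8 | potassium enolate of 7 (not isolated) | [K]OC1=C(CC=C)[C@H](CO1)/C=C(\C)CO[Si](C)(C)C(C)(C)C | intermediate
9 | (3R,4S)-3-hydroxy-3-(prop-2-en-1-yl)-4-[(1E)-3-(TBS-oxy)-2-methylprop-1-en-1-yl]oxolan-2-one | O=C1OC[C@@H]([C@]1(O)CC=C)/C=C(\C)CO[Si](C)(C)C(C)(C)C | intermediate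
10 | (3R,4S)-3-(prop-2-en-1-yl)-4-[(1E)-3-(TBS-oxy)-2-methylprop-1-en-1-yl]oxolane-2,3-diol (both anomers) | OC1OC[C@@H]([C@]1(O)CC=C)/C=C(\C)CO[Si](C)(C)C(C)(C)C | intermediate
11 | 2-[(2E)-but-2-en-1-yl]-4,4,5,5-tetramethyl-1,3,2-dioxaborolane | C/C=C/CB1OC(C)(C)C(C)(C)O1 | starting material
12 | (2S,3R,4R,5R)-2-[(1E)-3-(TBS-oxy)-2-methylprop-1-en-1-yl]-5-methyl-3-(prop-2-en-1-yl)hept-6-ene-1,3,4-triol | O[C@H]([C@H](C)C=C)[C@@](O)(CC=C)[C@H](CO)/C=C(\C)CO[Si](C)(C)C(C)(C)C | intermediate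
13 | (2S,3E)-2-{(4R,5R)-5-[(2R)-but-3-en-2-yl]-2,2-dimethyl-4-(prop-2-en-1-yl)-1,3-dioxolan-4-yl}-5-(TBS-oxy)-4-methylpent-3-en-1-ol | CC1(C)O[C@H]([C@H](C)C=C)[C@@](O1)(CC=C)[C@H](CO)/C=C(\C)CO[Si](C)(C)C(C)(C)C | intermediate
14 | (2R,3E)-2-{(4R,5R)-5-[(2R)-but-3-en-2-yl]-2,2-dimethyl-4-(prop-2-en-1-yl)-1,3-dioxolan-4-yl}-5-(TBS-oxy)-4-methylpent-3-enal | CC1(C)O[C@H]([C@H](C)C=C)[C@@](O1)(CC=C)[C@H](C=O)/C=C(\C)CO[Si](C)(C)C(C)(C)C | intermediate
15 | (4R,5R,6S,7S,8R)-4-[(2R)-but-3-en-2-yl]-6-[(1E)-3-(TBS-oxy)-2-methylprop-1-en-1-yl]-2,2,8-trimethyl-1,3-dioxaspiro[4.4]nonan-7-ol | CC1(C)O[C@H]([C@H](C)C=C)[C@@]2(O1)C[C@@H](C)[C@H](O)[C@@H]2/C=C(\C)CO[Si](C)(C)C(C)(C)C | intermediate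
16 | (4R,5R,6S,7S,8R)-4-[(2R)-but-3-en-2-yl]-6-[(1E)-3-(TBS-oxy)-2-methylprop-1-en-1-yl]-2,2,8-trimethyl-1,3-dioxaspiro[4.4]nonan-7-yl benzoate | CC1(C)O[C@H]([C@H](C)C=C)[C@@]2(O1)C[C@@H](C)[C@H](OC(=O)c3ccccc3)[C@@H]2/C=C(\C)CO[Si](C)(C)C(C)(C)C | intermediate
17 | (1S,2S,3R,5R)-3-hydroxy-3-[(1R,2R)-1-hydroxy-2-methylbut-3-en-1-yl]-2-[(1E)-3-hydroxy-2-methylprop-1-en-1-yl]-5-methylcyclopentyl benzoate | O[C@H]([C@H](C)C=C)[C@@]1(O)C[C@@H](C)[C@H](OC(=O)c2ccccc2)[C@@H]1/C=C(\C)CO | intermediate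
18 | (1S,2S,3R,5R)-3-hydroxy-3-[(1R,2R)-1-hydroxy-2-methylbut-3-en-1-yl]-5-methyl-2-[(1E)-2-methyl-3-oxoprop-1-en-1-yl]cyclopentyl benzoate | O[C@H]([C@H](C)C=C)[C@@]1(O)C[C@@H](C)[C@H](OC(=O)c2ccccc2)[C@@H]1/C=C(\C)C=O | intermediate
19 | (1S,2S,3R,5R)-3-acetoxy-3-[(1R,2R)-1-acetoxy-2-methylbut-3-en-1-yl]-5-methyl-2-[(1E)-2-methyl-3-oxoprop-1-en-1-yl]cyclopentyl benzoate | CC(=O)O[C@H]([C@H](C)C=C)[C@@]1(OC(C)=O)C[C@@H](C)[C@H](OC(=O)c2ccccc2)[C@@H]1/C=C(\C)C=O | intermediate
20 | 2,2-dimethylbut-3-enoic acid | C=CC(C)(C)C(=O)O | starting material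
21 | dilithium 3,3-dimethylpent-4-ene-2,2-diolate (not isolated) | C=CC(C)(C)C(C)(O[Li])O[Li] | intermediate
22 | 3,3-dimethylpent-4-en-2-one | C=CC(C)(C)C(C)=O | intermediate
23 | (1S,2S,3R,5R)-3-acetoxy-3-[(1R,2R,3E)-1-acetoxy-2,5,5-trimethyl-6-oxohept-3-en-1-yl]-5-methyl-2-[(1E)-2-methyl-3-oxoprop-1-en-1-yl]cyclopentyl benzoate | CC(=O)O[C@H]([C@H](C)/C=C/C(C)(C)C(C)=O)[C@@]1(OC(C)=O)C[C@@H](C)[C@H](OC(=O)c2ccccc2)[C@@H]1/C=C(\C)C=O | target

Total step count: 15.
Longest linear sequence: 14 steps (steps 1 to 13, then 15; step 14 is a one-step side branch).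

Steps most likely to fail

Step 9 (key step). The likely failure is loss of facial control at the ketyl carbon: if HMPA-saturated samarium cannot hold the anti, chelate-supported transition state, the ketyl oxygen closes syn to the alkene and C3 forms with the opposite configuration. Lesser risks are 6-exo closure onto the butenyl group and isomerisation of the β,γ-unsaturated aldehyde before it is reduced. The fallback replaces reliance on the radical transition state by stereochemical correction through invertive esterification. It sets out from 14: the cyclisation product with the epimeric hydroxyl, (4R,5R,6S,7R,8R)-4-[(2R)-but-3-en-2-yl]-6-[(1E)-3-(TBS-oxy)-2-methylprop-1-en-1-yl]-2,2,8-trimethyl-1,3-dioxaspiro[4.4]nonan-7-ol F1, is not benzoylated with retention but treated with benzoic acid, PPh3 and diisopropyl azodicarboxylate in toluene (Mitsunobu reaction). This installs the benzoate with inversion at C3, and the fallback comes back to the route at 16.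

Step 15. The likely failure is slow, unselective metathesis: the alkylidene from the quaternary-substituted olefin 22 forms sluggishly and the allylically branched vinyl group of 19 is itself hindered, so catalyst decay and self-coupling of 19 may outrun the cross-coupling. The fallback makes the C10–C11 bond by an aldol reaction and the C11=C12 double bond by dehydration, with no metathesis. It sets out from 16.
- Hydroboration of the monosubstituted vinyl group with 9-BBN (THF; NaBO3·4H2O) should give the primary alcohol (16 with the butenyl group as (2R)-4-hydroxybutan-2-yl) F2.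
- Dess–Martin oxidation gives the aldehyde (the (2R)-4-oxobutan-2-yl analogue) F3.
- Mukaiyama aldol addition of trimethyl[(3-methylbut-2-en-2-yl)oxy]silane (BF3·OEt2, CH2Cl2, −78 °C) builds the quaternary carbon and gives the β-hydroxy ketone (the 4-hydroxy-5,5-dimethyl-6-oxoheptan-2-yl analogue, mixed at the carbinol carbon) F4.
- Dehydration with the Burgess reagent (toluene, 80 °C), possible only toward C12, should give the E-enone (the (2R,3E)-5,5-dimethyl-6-oxohept-3-en-2-yl analogue of 16) F5.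
- p-TsOH in MeOH gives the triol (17 carrying the complete oxoheptenyl arm) F6, and MnO2 gives the enal diol (18 carrying the complete oxoheptenyl arm) F7.
- Acetylation as in step 13 comes back to the route at 23.

Step 6. The likely failure is slow, poorly face-selective crotyl transfer: the aldehyde is present only as the minor open form of lactol 10 and carries free hydroxyls, so an uncatalysed background reaction and the Felkin-type bias of the quaternary α-carbon may compete with catalyst control. The fallback uses a protected open-chain aldehyde and a stoichiometric chiral crotylborane. It sets out from lactone 9.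
- Aminolysis with MeNHOMe·HCl/AlMe3 gives (2R)-2-hydroxy-2-[(2S,3E)-1-hydroxy-5-(TBS-oxy)-4-methylpent-3-en-2-yl]-N-methoxy-N-methylpent-4-enamide F8.
- 2,2-Dimethoxypropane/PPTS closes the six-membered acetonide across the primary and tertiary hydroxyls to give (4R,5S)-N-methoxy-N,2,2-trimethyl-4-(prop-2-en-1-yl)-5-[(1E)-3-(TBS-oxy)-2-methylprop-1-en-1-yl]-1,3-dioxane-4-carboxamide F9.
- i-Bu2AlH (THF, −78 °C) gives the corresponding (4R,5S)-1,3-dioxane-4-carbaldehyde F10.
- Brown crotylboration with (E)-crotyldiisopinocampheylborane of the (−)-α-pinene series (from (+)-B-methoxydiisopinocampheylborane, trans-but-2-ene, n-BuLi/KOt-Bu, BF3·OEt2; −78 °C; NaBO3 work-up) should give, under reagent control, (1R,2R)-1-{(4R,5S)-2,2-dimethyl-4-(prop-2-en-1-yl)-5-[(1E)-3-(TBS-oxy)-2-methylprop-1-en-1-yl]-1,3-dioxan-4-yl}-2-methylbut-3-en-1-ol F11.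
- PPTS in acetone then lets the acetonide migrate to the thermodynamically preferred dioxolane across C14/C15, and the fallback comes back to the route at 13.

Further compounds

F1 | step 9 | (4R,5R,6S,7R,8R)-4-[(2R)-but-3-en-2-yl]-6-[(1E)-3-(TBS-oxy)-2-methylprop-1-en-1-yl]-2,2,8-trimethyl-1,3-dioxaspiro[4.4]nonan-7-ol | CC1(C)O[C@H]([C@H](C)C=C)[C@@]2(O1)C[C@@H](C)[C@@H](O)[C@@H]2/C=C(\C)CO[Si](C)(C)C(C)(C)C
F2 | step 15 | (4R,5R,6S,7S,8R)-4-[(2R)-4-hydroxybutan-2-yl]-6-[(1E)-3-(TBS-oxy)-2-methylprop-1-en-1-yl]-2,2,8-trimethyl-1,3-dioxaspiro[4.4]nonan-7-yl benzoate | CC1(C)O[C@H]([C@H](C)CCO)[C@@]2(O1)C[C@@H](C)[C@H](OC(=O)c3ccccc3)[C@@H]2/C=C(\C)CO[Si](C)(C)C(C)(C)C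
F3 | step 15 | (4R,5R,6S,7S,8R)-4-[(2R)-4-oxobutan-2-yl]-6-[(1E)-3-(TBS-oxy)-2-methylprop-1-en-1-yl]-2,2,8-trimethyl-1,3-dioxaspiro[4.4]nonan-7-yl benzoate | CC1(C)O[C@H]([C@H](C)CC=O)[C@@]2(O1)C[C@@H](C)[C@H](OC(=O)c3ccccc3)[C@@H]2/C=C(\C)CO[Si](C)(C)C(C)(C)C
F4 | step 15 | (4R,5R,6S,7S,8R)-4-[(2R)-4-hydroxy-5,5-dimethyl-6-oxoheptan-2-yl]-6-[(1E)-3-(TBS-oxy)-2-methylprop-1-en-1-yl]-2,2,8-trimethyl-1,3-dioxaspiro[4.4]nonan-7-yl benzoate (both carbinol epimers) | CC1(C)O[C@H]([C@H](C)CC(O)C(C)(C)C(C)=O)[C@@]2(O1)C[C@@H](C)[C@H](OC(=O)c3ccccc3)[C@@H]2/C=C(\C)CO[Si](C)(C)C(C)(C)C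
F5 | step 15 | (4R,5R,6S,7S,8R)-4-[(2R,3E)-5,5-dimethyl-6-oxohept-3-en-2-yl]-6-[(1E)-3-(TBS-oxy)-2-methylprop-1-en-1-yl]-2,2,8-trimethyl-1,3-dioxaspiro[4.4]nonan-7-yl benzoate | CC1(C)O[C@H]([C@H](C)/C=C/C(C)(C)C(C)=O)[C@@]2(O1)C[C@@H](C)[C@H](OC(=O)c3ccccc3)[C@@H]2/C=C(\C)CO[Si](C)(C)C(C)(C)C
F6 | step 15 | (1S,2S,3R,5R)-3-hydroxy-3-[(1R,2R,3E)-1-hydroxy-2,5,5-trimethyl-6-oxohept-3-en-1-yl]-2-[(1E)-3-hydroxy-2-methylprop-1-en-1-yl]-5-methylcyclopentyl benzoate | O[C@H]([C@H](C)/C=C/C(C)(C)C(C)=O)[C@@]1(O)C[C@@H](C)[C@H](OC(=O)c2ccccc2)[C@@H]1/C=C(\C)CO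
F7 | step 15 | (1S,2S,3R,5R)-3-hydroxy-3-[(1R,2R,3E)-1-hydroxy-2,5,5-trimethyl-6-oxohept-3-en-1-yl]-5-methyl-2-[(1E)-2-methyl-3-oxoprop-1-en-1-yl]cyclopentyl benzoate | O[C@H]([C@H](C)/C=C/C(C)(C)C(C)=O)[C@@]1(O)C[C@@H](C)[C@H](OC(=O)c2ccccc2)[C@@H]1/C=C(\C)C=O
F8 | step 6 | (2R)-2-hydroxy-2-[(2S,3E)-1-hydroxy-5-(TBS-oxy)-4-methylpent-3-en-2-yl]-N-methoxy-N-methylpent-4-enamide | CON(C)C(=O)[C@@](O)(CC=C)[C@H](CO)/C=C(\C)CO[Si](C)(C)C(C)(C)C
F9 | step 6 | (4R,5S)-N-methoxy-N,2,2-trimethyl-4-(prop-2-en-1-yl)-5-[(1E)-3-(TBS-oxy)-2-methylprop-1-en-1-yl]-1,3-dioxane-4-carboxamide | CON(C)C(=O)[C@]1(CC=C)OC(C)(C)OC[C@@H]1/C=C(\C)CO[Si](C)(C)C(C)(C)C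
F10 | step 6 | (4R,5S)-2,2-dimethyl-4-(prop-2-en-1-yl)-5-[(1E)-3-(TBS-oxy)-2-methylprop-1-en-1-yl]-1,3-dioxane-4-carbaldehyde | O=C[C@]1(CC=C)OC(C)(C)OC[C@@H]1/C=C(\C)CO[Si](C)(C)C(C)(C)C
F11 | step 6 | (1R,2R)-1-{(4R,5S)-2,2-dimethyl-4-(prop-2-en-1-yl)-5-[(1E)-3-(TBS-oxy)-2-methylprop-1-en-1-yl]-1,3-dioxan-4-yl}-2-methylbut-3-en-1-ol | O[C@H]([C@H](C)C=C)[C@]1(CC=C)OC(C)(C)OC[C@@H]1/C=C(\C)CO[Si](C)(C)C(C)(C)C
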